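## Structural features

The target is a methylene-bridged pair of phloroglucinol-derived rings. Ring A is a fully substituted acylphloroglucinol monomethyl ether (a1 (R)-2-methylbutanoyl, a2 OH, a3 CH3, a4 OCH3, a5 CH2, a6 OH). Ring B is the benzo ring of a 5,7-dihydroxy-2,2,6-trimethylchroman-4-one, and a5 is joined through one CH2 to C8. The only stereocentre is the (R)-configured α-carbon of the butanoyl chain; it has no stereogenic neighbour, but it lies next to an aryl ketone and can enolise under base or strong acid. Fragile elements are the diarylmethane between two electron-rich nuclei (acid-labile by retro-Friedel–Crafts cleavage), the free polyphenol, the chromanone (retro-oxa-Michael under strong base) and that α-stereocentre. The real difficulty is the substitution pattern: both benzene rings are hexasubstituted and each carries three oxygens in different states. The three oxygens of ring B (C5, C7, C8a) must be told apart so that the gem-dimethylpyranone closes on the C8a oxygen, and in ring A only the oxygen flanked by the methyl-bearing and methylene-bearing carbons is methylated. In addition, C4a of ring B and a1 of ring A are both highly nucleophilic aromatic positions that must receive two different acyl groups. The key step exploits the 1,3,5-trioxygenated ring B: a four-carbon vinylketene supplies C8a, C4a, C5 and C6 (with the C6 methyl and C5 oxygen), and a two-carbon ynol ether supplies C8 (carrying the bridging CH2 and ring A) and C7, so C8a arrives as free OH, C7 as silyl ether and C5 as benzyl ether.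

## Logic of the disconnections

30 ⇒ 29 ⇒ 28. Only O–benzyl and O–silicon bonds are cut. The last two operations are therefore deprotections under neutral or buffered conditions, which is what the enolisable α-stereocentre and the acid-labile diarylmethane require. The demand is that the three benzyl ethers and the silyl ether survive everything before.

28 ⇒ 25 + 26. The a1–acyl bond is cut. In 25 ring B is fully substituted, so a1 is the only free carbon on either electron-rich ring and no regiochemical question remains. The chiral unit is taken from the pool and enters late, so it meets only three further steps. The forward step must acylate a doubly flanked position without Lewis acids that strip benzyl ethers and without racemisation. This is why the mixed anhydride 27 is used, not an acid chloride with a metal halide, and why the silyl ether is kept on C7 until after this step so that no free hydroxyl is acylated.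

25 ⇒ 24 ⇒ 23 ⇒ 21 + 22 ⇒ 20. The bonds O1–C2, C3–C4 and C4–C4a are cut. In 20 the C8a hydroxyl is the only free OH and C4a the only free ortho carbon. A phenoxide-directed delivery of one carbon uses that hydroxyl as the handle and never offers an electrophile to a1 of ring A. The shorter ester/Fries sequence would do so under Lewis acid (acyl crossover, benzyl loss), and its photochemical variant would expose three benzyl aryl ethers to ultraviolet light. For that reason the formylation route is preferred here at the cost of one operation. The demand is that the ionisable diol 23 is carried on without purification.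

20 ⇒ 9 + 15. The bonds C8–C8a and C6–C7 are cut (the C8a–C4a bond is broken and re-formed in the forward cascade). This removes ring B in one operation and turns the differentiation of its three oxygens into a matter of which component carries which oxygen. The forward step needs one orientation of the ketene–alkyne cycloaddition and a cyclobutenone that opens at a temperature the siloxyalkyne tolerates.

9 ⇒ 6 ⇒ 5 ⇒ 4. The bond between the ester carbonyl carbon and the new alkyne carbon is cut (ynolate 8 arises from ester 6 by insertion of one carbon through 7). Then the benzylic C–C bond of the arylacetic ester is traced back to the aldehyde carbon by a one-carbon homologation through 5. The demand is that addition to the ester outruns enolisation of its acidic benzylic position and that excess alkyllithium is kept cold.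

4 ⇒ 3 ⇒ 2 ⇒ 1. One O–CH3 bond, two O–benzyl bonds and the aryl–CHO bond are cut. Because 1 is symmetric, formylation can give only one aldehyde. The aldehyde then ranks the three hydroxyls (para, ortho and unhindered, ortho and buttressed by the methyl), so the oxygen between the formyl-bearing and methyl-bearing carbons is the one left for methylation. A resorcinol that already carries the O-methyl group was rejected as the origin of ring A. It would need two successive ring substitutions, each competing with the site between the two free oxygens.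

15 ⇒ 14 ⇒ 13 ⇒ 11 + 12 (from 10). The benzyl–oxygen bond is cut, then the four-membered ring is cut into an ynol ether and ketene. The regiochemistry of that cycloaddition places the methyl on C2 and the oxygen on C3 without ambiguity.

## Other disconnections considered

Alternative 1: The cut runs through ring A at a5–a6 and a1–a2. The partners are anhydride A2 (a2 to a5 plus one carbonyl that leaves) and ynone A3 (a1, a6 and the chiral acyl group).
- Forward step: deprotonated A2 adds through a5 to the ethoxy-bearing alkyne carbon of A3, the vinyl anion closes on the anhydride carbonyl, CO2 is lost and A1 aromatises. Chelation-controlled de-ethylation and hydrogenolysis would finish.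
- In favour: the hexasubstituted ring A and the acyl group arrive together with no electrophilic substitution at a hindered carbon, which is better than step 14 of the chosen plan. If the anhydride reacted through a3 instead, the isomeric ethyl ether would converge on the same polyphenol, so the orientation is immaterial.
- Against: the anhydride anion is a base and the stereocentre of A3 lies α to an ynone carbonyl, so configurational erosion is a real threat. An ethyl ether must later be removed by a boron halide beside the a4 methyl ether and the acid-labile diarylmethane. A2 already contains the finished ring B, whose oxygen differentiation this disconnection does not address.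
- Comparison: structurally it solves ring A and leaves ring B open, the reverse of the chosen plan. Mechanistically it is anionic where the chosen key step is neutral and pericyclic. On step economy it is estimated equal at best, because A2 needs the chromanone with a one-carbon handle at C8.

Alternative 2: The cut is the C4–C4a bond (with O1–C2 formed beforehand by etherification).
- Forward step: heating A5 triggers the [3,3] shift of the 1,1-dimethylpropargyl group from the C8a oxygen to C4a, a hydrogen shift and 6π oxa-electrocyclisation to the chromene A4.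
- In favour: the cascade is neutral and intramolecular. It is the equal of the chosen pyranone construction in regiochemical security, since C4a is the only open ortho carbon. It is better in avoiding organometallic addition and the sensitive diol 23.
- Against: it stops at the chromene oxidation level, so C4 must still be oxygenated regioselectively (Markovnikov hydration, then oxidation), two further operations next to benzyl ethers and the stereocentre. A5 also presupposes a ring B whose C8a oxygen alone is free.
- Comparison: this alternative is complementary to the chosen benzannulation and not a replacement for it, because it could start from 20. Mechanistically both key steps are thermal pericyclic cascades. On step economy it needs about four operations from the free phenol to the chromanone against three in the chosen plan.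

Alternative 3: The cut is the a1–a6 bond of ring A.
- Forward step: methoxide opens the lactone of pyrone A7 and the methylene of its oxoalkyl arm condenses on the liberated ester carbonyl (Claisen closure), giving A6 after aromatisation.
- In favour: the placement of methyl, methoxy and methylene on ring A is fixed by construction, which is better than the chosen plan's reliance on selective benzylation in step 2. Ring A needs no protecting groups and only hydrogenolysis follows, a shorter endgame.
- Against: hot methoxide acts on a ketone whose α-carbon is the stereocentre, both in the open triketide and in the product, so the single enantiomer is unlikely to survive intact. The chromanone can also open by retro-oxa-Michael reaction. Assembly of A7 requires strongly basic acylation with the chiral unit.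
- Comparison: structurally elegant and biomimetic. Mechanistically it is under thermodynamic, anionic control, where the chosen plan never exposes the stereocentre to base. Overall step count is estimated as roughly equal once A7 is made.

Key step: step 10

Remark (assumptions): ketene is not sold and is generated on demand by cracking acetone (10). The atom mapping of the benzannulation was re-derived (ketene carbon → C8a, siloxy carbon → C7, benzyloxy carbon → C5) and agrees with 9, 15 and 20, so no structure needed correcting.

## Steps

Step 1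
Reactants: 1 2-methylbenzene-1,3,5-triol
Product: 2 2,4,6-trihydroxy-3-methylbenzaldehyde
Conditions: POCl3 (1.1 equiv), DMF (1.5 equiv), EtOAc, 0 °C → rt; then H2O, 50 °C
Reagents that add atoms: N,N-dimethylformamide, CN(C)C=O; water, O
Why: Vilsmeier–Haack formylation of a phloroglucinol nucleus; the two free ring positions of 1 are equivalent by symmetry, so only one monoaldehyde can form, and limiting the chloroiminium salt should suppress double formylation.

Step 2
Reactants: 2 2,4,6-trihydroxy-3-methylbenzaldehyde
Product: 3 4,6-bis(benzyloxy)-2-hydroxy-3-methylbenzaldehyde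
Conditions: BnBr (2.05 equiv), K2CO3 (2.2 equiv), DMF, 0 °C → rt
Reagents that add atoms: benzyl bromide, BrCc1ccccc1
Why: Williamson etherification under weak base; the hydroxyl para to the aldehyde is the most acidic and should react first, and of the two chelated ortho hydroxyls the one at C6 (flanked by hydrogen) should be benzylated in preference to the one at C2, which is buttressed by the C3 methyl.

Step 3
Reactants: 3 4,6-bis(benzyloxy)-2-hydroxy-3-methylbenzaldehyde
Product: 4 4,6-bis(benzyloxy)-2-methoxy-3-methylbenzaldehyde
Conditions: MeI (3 equiv), K2CO3 (2 equiv), DMF, 50 °C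
Reagents that add atoms: iodomethane, CI
Why: O-methylation of the remaining hindered, hydrogen-bonded phenol under forcing but standard Williamson conditions; this fixes the methyl ether on the oxygen lying between the formyl-bearing and the methyl-bearing carbons.

Step 4
Reactants: 4 4,6-bis(benzyloxy)-2-methoxy-3-methylbenzaldehyde
Product: 5 1,5-bis(benzyloxy)-3-methoxy-2-methyl-4-[2-(methylsulfanyl)-2-(methylsulfinyl)ethenyl]benzene (alkene isomers, racemic at sulfur)
Conditions: CH3S(O)CH2SCH3 (1.5 equiv), BnMe3N+ OH− (40% in MeOH, 0.5 equiv), THF, reflux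
Reagents that add atoms: methyl (methylsulfanyl)methyl sulfoxide, CS(=O)CSC
Why: Knoevenagel-type condensation of an aromatic aldehyde with the acidic methylene of the dithioacetal S-oxide; alkene geometry and the sulfur stereocentre are irrelevant because both are destroyed in step 5.

Step 5
Reactants: 5 1,5-bis(benzyloxy)-3-methoxy-2-methyl-4-[2-(methylsulfanyl)-2-(methylsulfinyl)ethenyl]benzene
Product: 6 ethyl 2-[2,4-bis(benzyloxy)-6-methoxy-5-methylphenyl]acetate
Conditions: HCl (saturated) in EtOH, 0 °C → rt
Reagents that add atoms: ethanol, CCO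
Why: acid-promoted ethanolysis of a ketene dithioacetal S-oxide (protonation at the benzylic carbon, capture of the thionium ion by ethanol, loss of both sulfur groups) should give the arylacetic ester, completing a one-carbon homologation of the aldehyde.

Step 6
Reactants: 6 ethyl 2-[2,4-bis(benzyloxy)-6-methoxy-5-methylphenyl]acetate
Product: 9 3-[2,4-bis(benzyloxy)-6-methoxy-5-methylphenyl]-1-(triisopropylsilyloxy)prop-1-yne, via dibromoketone enolate 7 (not isolated), via lithium ynolate 8 (not isolated)
Conditions: CH2Br2 (2.2 equiv), lithium 2,2,6,6-tetramethylpiperidide (2.1 equiv), THF, −78 °C; LiN(SiMe3)2 (2 equiv), −78 °C; n-BuLi (4 equiv), −78 → −20 °C; i-Pr3SiOTf (3 equiv), −78 → 0 °C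
Reagents that add atoms: dibromomethane, BrCBr; triisopropylsilyl trifluoromethanesulfonate, CC(C)[Si](OS(=O)(=O)C(F)(F)F)(C(C)C)C(C)C
Why: Kowalski homologation: dibromomethyllithium adds to the ester and base converts the adduct into enolate 7; bromine–lithium exchange then triggers the carbenoid 1,2-shift to ynolate 8, which the bulky silyl triflate should trap on oxygen to give the siloxyalkyne.

Step 7
Reactants: 10 acetone; 11 1-ethoxy-1-propyne
Product: 13 3-ethoxy-2-methylcyclobut-2-en-1-one, via ketene 12 (not isolated)
Conditions: acetone, 700 °C (ketene generator); gas stream into 11, CH2Cl2, 0 °C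
Reagents that add atoms: none
Why: thermal [2+2] cycloaddition of ketene with an ynol ether; the nucleophilic methyl-bearing alkyne carbon bonds to the ketene carbonyl carbon, which places the methyl on C2 and the ethoxy group on C3.

Step 8
Reactants: 13 3-ethoxy-2-methylcyclobut-2-en-1-one
Product: 14 3-hydroxy-2-methylcyclobut-2-en-1-one (enol form of 2-methylcyclobutane-1,3-dione)
Conditions: 1 M HCl, THF/H2O, 0 °C → rt
Reagents that add atoms: water, O
Why: acid hydrolysis of a vinylogous ester to the strongly acidic, fully enolised 1,3-dione.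

Step 9
Reactants: 14 3-hydroxy-2-methylcyclobut-2-en-1-one
Product: 15 3-(benzyloxy)-2-methylcyclobut-2-en-1-one
Conditions: BnOH (1.1 equiv), PPh3 (1.2 equiv), DIAD (1.2 equiv), THF, 0 °C → rt
Reagents that add atoms: benzyl alcohol, OCc1ccccc1
Why: Mitsunobu O-alkylation of a vinylogous acid, a standard reaction of acidic cyclic 1,3-diones; the neutral conditions avoid the ring cleavage that free alkoxide or hot alcohol can cause in cyclobutane-1,3-diones.

Step 10
Reactants: 9 3-[2,4-bis(benzyloxy)-6-methoxy-5-methylphenyl]-1-(triisopropylsilyloxy)prop-1-yne; 15 3-(benzyloxy)-2-methylcyclobut-2-en-1-one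
Product: 20 5-(benzyloxy)-2-{[2,4-bis(benzyloxy)-6-methoxy-5-methylphenyl]methyl}-4-methyl-3-[(triisopropylsilyl)oxy]phenol, via vinylketene 16 (not isolated), via vinylcyclobutenone 17 (not isolated), via dienylketene 18 (not isolated), via cyclohexadienone 19 (not isolated)
Conditions: 15 (1.2 equiv), toluene (0.3 M, degassed), sealed tube, 110 °C
Reagents that add atoms: none
Why: Danheiser benzannulation, a four-stage pericyclic cascade. Thermal 4π-electrocyclic opening of 15 gives vinylketene 16. Regioselective [2+2] cycloaddition of the ketene C=C of 16 with the siloxyalkyne joins the ketene carbonyl carbon to the benzyl-substituted alkyne carbon (the C8–C8a bond) and the methyl-bearing ketene carbon to the siloxy carbon (the C6–C7 bond), giving 17. A second 4π opening converts 17 into dienylketene 18, and 6π-electrocyclic closure of 18 between the ketene carbon and the terminal methylene (the C8a–C4a bond) closes ring B as dienone 19, which tautomerises to phenol 20. The closest known reaction type is the thermal benzannulation of cyclobutenones with trialkylsiloxyalkynes to resorcinol monosilyl ethers. Ring B is thus closed by a disrotatory 6π electrocyclisation, the four-membered ring of 17 being only a relay, and no stereocentre survives because the racemic quaternary carbon of 17 is lost on aromatisation. The selectivity needed is the orientation of the [2+2] step, which the polarisation of the ynol ether secures: its carbon remote from oxygen is the nucleophile and attacks the electrophilic ketene carbonyl carbon. The ketene oxygen therefore emerges as the only free hydroxyl (C8a), the alkyne oxygen as the silyl ether (C7) and the cyclobutenone oxygen as the benzyl ether (C5), with C4a unsubstituted, under neutral conditions that leave ring A untouched.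

Step 11
Reactants: 20 5-(benzyloxy)-2-{[2,4-bis(benzyloxy)-6-methoxy-5-methylphenyl]methyl}-4-methyl-3-[(triisopropylsilyl)oxy]phenol
Product: 21 6-(benzyloxy)-3-{[2,4-bis(benzyloxy)-6-methoxy-5-methylphenyl]methyl}-2-hydroxy-5-methyl-4-[(triisopropylsilyl)oxy]benzaldehyde
Conditions: MgCl2 (2 equiv), Et3N (4 equiv), (CH2O)n (6 equiv), THF, reflux; then 1 M HCl
Reagents that add atoms: formaldehyde (as paraformaldehyde), C=O
Why: magnesium phenoxide-directed ortho-formylation (Casnati–Skattebøl reaction): formaldehyde is delivered within the magnesium chelate to the only free ortho carbon, C4a, and the benzylic alkoxide is oxidised by hydride transfer to a second formaldehyde; ring A has no free hydroxyl and should stay untouched although a1 is the more electron-rich carbon.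

Step 12
Reactants: 21 6-(benzyloxy)-3-{[2,4-bis(benzyloxy)-6-methoxy-5-methylphenyl]methyl}-2-hydroxy-5-methyl-4-[(triisopropylsilyl)oxy]benzaldehyde; 22 2-methylprop-1-en-1-ylmagnesium bromide
Product: 23 1-[6-(benzyloxy)-3-{[2,4-bis(benzyloxy)-6-methoxy-5-methylphenyl]methyl}-2-hydroxy-5-methyl-4-[(triisopropylsilyl)oxy]phenyl]-3-methylbut-2-en-1-ol (racemic, used crude)
Conditions: 22 (3 equiv, 0.5 M in THF), THF, −20 → 0 °C; then pH 7 buffer
Reagents that add atoms: none
Why: 1,2-addition of an alkenyl Grignard reagent to the salicylaldehyde after the first equivalent has deprotonated the phenol; the new carbinol centre forms as a racemate and is removed in step 13.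

Step 13
Reactants: 23 1-[6-(benzyloxy)-3-{[2,4-bis(benzyloxy)-6-methoxy-5-methylphenyl]methyl}-2-hydroxy-5-methyl-4-[(triisopropylsilyl)oxy]phenyl]-3-methylbut-2-en-1-ol
Product: 25 5-(benzyloxy)-8-{[2,4-bis(benzyloxy)-6-methoxy-5-methylphenyl]methyl}-2,2,6-trimethyl-7-[(triisopropylsilyl)oxy]chroman-4-one, via hydroxyaryl enone 24 (not isolated)
Conditions: MnO2 (activated, 15 equiv), CH2Cl2, rt; filter; DBU (0.3 equiv), CH2Cl2, rt
Reagents that add atoms: none
Why: MnO2 oxidises the doubly activated (benzylic and allylic) alcohol to enone 24; the amidine base then triggers 6-endo-trig oxa-Michael addition of the C8a phenoxide, the only free hydroxyl of ring B, to the β,β-dimethyl enone, so the pyranone closes on the correct oxygen.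

Step 14
Reactants: 25 5-(benzyloxy)-8-{[2,4-bis(benzyloxy)-6-methoxy-5-methylphenyl]methyl}-2,2,6-trimethyl-7-[(triisopropylsilyl)oxy]chroman-4-one; 26 (2R)-2-methylbutanoic acid
Product: 28 5-(benzyloxy)-8-({2,4-bis(benzyloxy)-6-methoxy-5-methyl-3-[(2R)-2-methylbutanoyl]phenyl}methyl)-2,2,6-trimethyl-7-[(triisopropylsilyl)oxy]chroman-4-one, via mixed anhydride 27 (not isolated)
Conditions: 26 (1.5 equiv), (CF3CO)2O (1.5 equiv), CH2Cl2, 0 °C, 30 min; then 25, H3PO4 (85%, 0.1 equiv), 0 °C → rt
Reagents that add atoms: none
Why: Friedel–Crafts acylation by a carboxylic–trifluoroacetic mixed anhydride, a known Lewis-acid-free acylation of trialkoxybenzenes; a1 is the only unsubstituted carbon of either electron-rich ring and is activated by two ortho benzyloxy groups and the para methoxy group. The acid-only medium forms neither ketene nor enolate from 27, so the (R) centre brought in with 26 should be retained.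

Step 15
Reactants: 28 5-(benzyloxy)-8-({2,4-bis(benzyloxy)-6-methoxy-5-methyl-3-[(2R)-2-methylbutanoyl]phenyl}methyl)-2,2,6-trimethyl-7-[(triisopropylsilyl)oxy]chroman-4-one
Product: 29 5-(benzyloxy)-8-({2,4-bis(benzyloxy)-6-methoxy-5-methyl-3-[(2R)-2-methylbutanoyl]phenyl}methyl)-7-hydroxy-2,2,6-trimethylchroman-4-one
Conditions: Bu4NF (1.2 equiv), AcOH (1.5 equiv), THF, 0 °C
Reagents that add atoms: none
Why: fluoride cleavage of an aryl silyl ether; the acetic acid buffer protonates the phenoxide as it forms and keeps the medium too weakly basic to enolise the α-branched ketone.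

Step 16
Reactants: 29 5-(benzyloxy)-8-({2,4-bis(benzyloxy)-6-methoxy-5-methyl-3-[(2R)-2-methylbutanoyl]phenyl}methyl)-7-hydroxy-2,2,6-trimethylchroman-4-one
Product: 30 8-({2,4-dihydroxy-6-methoxy-5-methyl-3-[(2R)-2-methylbutanoyl]phenyl}methyl)-5,7-dihydroxy-2,2,6-trimethylchroman-4-one (CNP0303209.1)
Conditions: H2 (1 atm), 10% Pd/C, EtOAc–MeOH (1:1), rt
Reagents that add atoms: none
Why: hydrogenolysis of three aryl benzyl ethers over Pd/C under neutral conditions; the chelated aryl ketones and the diarylmethane should not be reduced and the stereocentre is not involved.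

## Compound list

1 | 2-methylbenzene-1,3,5-triol | Cc1c(O)cc(O)cc1O | starting material
2 | 2,4,6-trihydroxy-3-methylbenzaldehyde | O=Cc1c(O)c(C)c(O)cc1O | intermediate
3 | 4,6-bis(benzyloxy)-2-hydroxy-3-methylbenzaldehyde | O=Cc1c(O)c(C)c(OCc2ccccc2)cc1OCc1ccccc1 | intermediate
4 | 4,6-bis(benzyloxy)-2-methoxy-3-methylbenzaldehyde | O=Cc1c(OC)c(C)c(OCc2ccccc2)cc1OCc1ccccc1 | intermediate
5 | 1,5-bis(benzyloxy)-3-methoxy-2-methyl-4-[2-(methylsulfanyl)-2-(methylsulfinyl)ethenyl]benzene (alkene isomers, racemic at sulfur) | CSC(=Cc1c(OC)c(C)c(OCc2ccccc2)cc1OCc1ccccc1)S(C)=O | intermediate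
6 | ethyl 2-[2,4-bis(benzyloxy)-6-methoxy-5-methylphenyl]acetate | CCOC(=O)Cc1c(OC)c(C)c(OCc2ccccc2)cc1OCc1ccccc1 | intermediate
7 | lithium 3-[2,4-bis(benzyloxy)-6-methoxy-5-methylphenyl]-1,1-dibromoprop-1-en-2-olate | [Li+].[O-]C(Cc1c(OC)c(C)c(OCc2ccccc2)cc1OCc1ccccc1)=C(Br)Br | intermediate
8 | lithium 3-[2,4-bis(benzyloxy)-6-methoxy-5-methylphenyl]prop-1-yn-1-olate | [Li+].[O-]C#CCc1c(OC)c(C)c(OCc2ccccc2)cc1OCc1ccccc1 | intermediate
9 | 3-[2,4-bis(benzyloxy)-6-methoxy-5-methylphenyl]-1-(triisopropylsilyloxy)prop-1-yne | COc1c(C)c(OCc2ccccc2)cc(OCc2ccccc2)c1CC#CO[Si](C(C)C)(C(C)C)C(C)C | intermediate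
10 | acetone | CC(C)=O | starting material
11 | 1-ethoxy-1-propyne | CCOC#CC | starting material
12 | ketene | C=C=O | intermediate
13 | 3-ethoxy-2-methylcyclobut-2-en-1-one | CCOC1=C(C)C(=O)C1 | intermediate
14 | 3-hydroxy-2-methylcyclobut-2-en-1-one (enol of 2-methylcyclobutane-1,3-dione) | CC1=C(O)CC1=O | intermediate
15 | 3-(benzyloxy)-2-methylcyclobut-2-en-1-one | CC1=C(OCc2ccccc2)CC1=O | intermediate
16 | 3-(benzyloxy)-2-methylbuta-1,3-dien-1-one | C=C(OCc1ccccc1)C(C)=C=O | intermediate
17 | 4-[1-(benzyloxy)ethenyl]-2-{[2,4-bis(benzyloxy)-6-methoxy-5-methylphenyl]methyl}-4-methyl-3-[(triisopropylsilyl)oxy]cyclobut-2-en-1-one (racemic) | O=C1C(Cc2c(OC)c(C)c(OCc3ccccc3)cc2OCc2ccccc2)=C(O[Si](C(C)C)(C(C)C)C(C)C)C1(C)C(=C)OCc1ccccc1 | intermediate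
18 | 5-(benzyloxy)-2-{[2,4-bis(benzyloxy)-6-methoxy-5-methylphenyl]methyl}-4-methyl-3-[(triisopropylsilyl)oxy]hexa-1,3,5-trien-1-one | O=C=C(Cc1c(OC)c(C)c(OCc2ccccc2)cc1OCc1ccccc1)C(O[Si](C(C)C)(C(C)C)C(C)C)=C(C)C(=C)OCc1ccccc1 | intermediate
19 | 5-(benzyloxy)-2-{[2,4-bis(benzyloxy)-6-methoxy-5-methylphenyl]methyl}-4-methyl-3-[(triisopropylsilyl)oxy]cyclohexa-2,4-dien-1-one | O=C1CC(OCc2ccccc2)=C(C)C(O[Si](C(C)C)(C(C)C)C(C)C)=C1Cc1c(OC)c(C)c(OCc2ccccc2)cc1OCc1ccccc1 | intermediate
20 | 5-(benzyloxy)-2-{[2,4-bis(benzyloxy)-6-methoxy-5-methylphenyl]methyl}-4-methyl-3-[(triisopropylsilyl)oxy]phenol | Oc1cc(OCc2ccccc2)c(C)c(O[Si](C(C)C)(C(C)C)C(C)C)c1Cc1c(OCc2ccccc2)cc(OCc2ccccc2)c(C)c1OC | intermediate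
21 | 6-(benzyloxy)-3-{[2,4-bis(benzyloxy)-6-methoxy-5-methylphenyl]methyl}-2-hydroxy-5-methyl-4-[(triisopropylsilyl)oxy]benzaldehyde | O=Cc1c(O)c(Cc2c(OCc3ccccc3)cc(OCc3ccccc3)c(C)c2OC)c(O[Si](C(C)C)(C(C)C)C(C)C)c(C)c1OCc1ccccc1 | intermediate
22 | 2-methylprop-1-en-1-ylmagnesium bromide | CC(C)=C[Mg]Br | starting material
23 | 1-[6-(benzyloxy)-3-{[2,4-bis(benzyloxy)-6-methoxy-5-methylphenyl]methyl}-2-hydroxy-5-methyl-4-[(triisopropylsilyl)oxy]phenyl]-3-methylbut-2-en-1-ol (racemic) | CC(C)=CC(O)c1c(O)c(Cc2c(OCc3ccccc3)cc(OCc3ccccc3)c(C)c2OC)c(O[Si](C(C)C)(C(C)C)C(C)C)c(C)c1OCc1ccccc1 | intermediate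
24 | 1-[6-(benzyloxy)-3-{[2,4-bis(benzyloxy)-6-methoxy-5-methylphenyl]methyl}-2-hydroxy-5-methyl-4-[(triisopropylsilyl)oxy]phenyl]-3-methylbut-2-en-1-one | CC(C)=CC(=O)c1c(O)c(Cc2c(OCc3ccccc3)cc(OCc3ccccc3)c(C)c2OC)c(O[Si](C(C)C)(C(C)C)C(C)C)c(C)c1OCc1ccccc1 | intermediate
25 | 5-(benzyloxy)-8-{[2,4-bis(benzyloxy)-6-methoxy-5-methylphenyl]methyl}-2,2,6-trimethyl-7-[(triisopropylsilyl)oxy]chroman-4-one | CC1(C)CC(=O)c2c(OCc3ccccc3)c(C)c(O[Si](C(C)C)(C(C)C)C(C)C)c(Cc3c(OCc4ccccc4)cc(OCc4ccccc4)c(C)c3OC)c2O1 | intermediate
26 | (2R)-2-methylbutanoic acid | CC[C@@H](C)C(O)=O | starting material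
27 | (2R)-2-methylbutanoic trifluoroacetic anhydride | CC[C@@H](C)C(=O)OC(=O)C(F)(F)F | intermediate
28 | 5-(benzyloxy)-8-({2,4-bis(benzyloxy)-6-methoxy-5-methyl-3-[(2R)-2-methylbutanoyl]phenyl}methyl)-2,2,6-trimethyl-7-[(triisopropylsilyl)oxy]chroman-4-one | CC[C@@H](C)C(=O)c1c(OCc2ccccc2)c(C)c(OC)c(Cc2c(O[Si](C(C)C)(C(C)C)C(C)C)c(C)c(OCc3ccccc3)c3c2OC(C)(C)CC3=O)c1OCc1ccccc1 | intermediate
29 | 5-(benzyloxy)-8-({2,4-bis(benzyloxy)-6-methoxy-5-methyl-3-[(2R)-2-methylbutanoyl]phenyl}methyl)-7-hydroxy-2,2,6-trimethylchroman-4-one | CC[C@@H](C)C(=O)c1c(OCc2ccccc2)c(C)c(OC)c(Cc2c(O)c(C)c(OCc3ccccc3)c3c2OC(C)(C)CC3=O)c1OCc1ccccc1 | intermediate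
30 | 8-({2,4-dihydroxy-6-methoxy-5-methyl-3-[(2R)-2-methylbutanoyl]phenyl}methyl)-5,7-dihydroxy-2,2,6-trimethylchroman-4-one | CC[C@@H](C)C(=O)c1c(O)c(C)c(OC)c(Cc2c(O)c(C)c(O)c3c2OC(C)(C)CC3=O)c1O | target

## Step count and least certain steps

Total: 16 steps. Longest linear sequence: 13 steps (steps 1–6, 10, 11–16); steps 7–9 form the convergent branch.

Step 10 (key step). The push–pull cyclobutenone 15 may open only slowly, so that at the temperature required the siloxyalkyne is lost by thermal silyl migration from oxygen to carbon, or the product phenol is acylated by surplus vinylketene.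
- Fallback: it sets out from 9 and rejoins the route at 16. The same vinylketene is generated at room temperature by photochemical Wolff rearrangement instead of electrocyclic opening.
- Commercial (benzyloxy)acetaldehyde is α-methylenated (aqueous CH2O, pyrrolidine, propionic acid) to 2-(benzyloxy)prop-2-enal F1. EtMgBr addition gives 2-(benzyloxy)pent-1-en-3-ol F2. Dess–Martin oxidation gives 2-(benzyloxy)pent-1-en-3-one F3. Detrifluoroacetylative diazo transfer (LiN(SiMe3)2, CF3CO2CH2CF3; then MsN3, Et3N) gives 2-(benzyloxy)-4-diazopent-1-en-3-one F4.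
- Irradiation of F4 at 350 nm with 9 in CH2Cl2 releases nitrogen, and migration of the alkenyl group gives 16. The cascade through 17, 18 and 19 is completed by warming to 80 °C and ends at 20.

Step 2. Discrimination between the two ortho hydroxyls may be incomplete, so benzylation could spread to the C2 oxygen or stop at the monoether; this would misplace the methyl ether of ring A.
- Fallback: it sets out from 2 and returns at 3. Exhaustive benzylation (BnBr 3.5 equiv, K2CO3, DMF, 60 °C) gives 2,4,6-tris(benzyloxy)-3-methylbenzaldehyde F5.
- Chelation-controlled mono-debenzylation with MgBr2·OEt2 (toluene/Et2O, rt) is then expected to remove the ortho benzyl group at C2, which is twisted out of plane by the neighbouring methyl. Here the selection rests on ether cleavage with relief of strain, not on alkylation rate.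

Step 6. Dibromomethyllithium may deprotonate the acidic benzylic position of the arylacetic ester instead of adding to it, and excess n-BuLi may metalate a1 between the two benzyloxy groups or a benzylic ether position.
- Fallback: it sets out from 6 and returns at 8. Reduction with i-Bu2AlH (CH2Cl2, −78 °C) gives 2-[2,4-bis(benzyloxy)-6-methoxy-5-methylphenyl]acetaldehyde F6.
- Ohira–Bestmann homologation (K2CO3, MeOH, 0 °C) gives 1,5-bis(benzyloxy)-3-methoxy-2-methyl-4-(prop-2-yn-1-yl)benzene F7.
- One equivalent of n-BuLi forms the lithium acetylide, which is oxidised with LiOOt-Bu (from t-BuOOH and LiN(SiMe3)2, THF, −78 → 0 °C) to ynolate 8. Silylation as in step 6 then gives 9.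

Step 11. Formylation at a carbon flanked by the benzyloxy group may stall, or the aldehyde may react further with formaldehyde on prolonged heating; the diol of step 12 may also ionise to an ortho-quinone methide and close to a chromene.
- Fallback: it sets out from 20 and returns at 24. Steglich esterification of the C8a hydroxyl with 3-methylbut-2-enoic acid (DCC, DMAP, CH2Cl2) gives 5-(benzyloxy)-2-{[2,4-bis(benzyloxy)-6-methoxy-5-methylphenyl]methyl}-4-methyl-3-[(triisopropylsilyl)oxy]phenyl 3-methylbut-2-enoate F8.
- Photo-Fries rearrangement (300 nm, cyclohexane) moves the acyl group within the solvent cage to C4a, the only open ortho or para site, giving 24; this is cyclised with DBU as in step 13.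
- The in-cage shift cannot deliver the acyl group to a1 of ring A. Its own weakness is competing photolysis of benzyl aryl ethers, which is why it is not the first choice.

Step 14. Acylation at the doubly flanked a1 with an α-branched acyl group may be slow; forcing it with stronger acid risks loss of benzyl groups and partial enolisation at the stereocentre.
- Fallback: it sets out from 25 and returns at 30. Desilylation (Bu4NF, AcOH, THF) gives 5-(benzyloxy)-8-{[2,4-bis(benzyloxy)-6-methoxy-5-methylphenyl]methyl}-7-hydroxy-2,2,6-trimethylchroman-4-one F9.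
- Hydrogenolysis (H2, Pd/C) gives 8-[(2,4-dihydroxy-6-methoxy-5-methylphenyl)methyl]-5,7-dihydroxy-2,2,6-trimethylchroman-4-one F10.
- Classical C-acylation of the free phloroglucinol ring with (2R)-2-methylbutanoyl chloride F11 (from 26 and oxalyl chloride) and AlCl3 in CH2Cl2/PhNO2 at 0 °C → rt then places the acyl group on a1, the only free ring carbon, and gives 30 directly.

## Further compounds

F1 | step 10 | 2-(benzyloxy)prop-2-enal | C=C(OCc1ccccc1)C=O
F2 | step 10 | 2-(benzyloxy)pent-1-en-3-ol (racemic) | CCC(O)C(=C)OCc1ccccc1
F3 | step 10 | 2-(benzyloxy)pent-1-en-3-one | CCC(=O)C(=C)OCc1ccccc1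
F4 | step 10 | 2-(benzyloxy)-4-diazopent-1-en-3-one | CC(=[N+]=[N-])C(=O)C(=C)OCc1ccccc1
F5 | step 2 | 2,4,6-tris(benzyloxy)-3-methylbenzaldehyde | O=Cc1c(OCc2ccccc2)c(C)c(OCc2ccccc2)cc1OCc1ccccc1
F6 | step 6 | 2-[2,4-bis(benzyloxy)-6-methoxy-5-methylphenyl]acetaldehyde | O=CCc1c(OC)c(C)c(OCc2ccccc2)cc1OCc1ccccc1
F7 | step 6 | 1,5-bis(benzyloxy)-3-methoxy-2-methyl-4-(prop-2-yn-1-yl)benzene | C#CCc1c(OC)c(C)c(OCc2ccccc2)cc1OCc1ccccc1
F8 | step 11 | 5-(benzyloxy)-2-{[2,4-bis(benzyloxy)-6-methoxy-5-methylphenyl]methyl}-4-methyl-3-[(triisopropylsilyl)oxy]phenyl 3-methylbut-2-enoate | CC(C)=CC(=O)Oc1cc(OCc2ccccc2)c(C)c(O[Si](C(C)C)(C(C)C)C(C)C)c1Cc1c(OCc2ccccc2)cc(OCc2ccccc2)c(C)c1OC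
F9 | step 14 | 5-(benzyloxy)-8-{[2,4-bis(benzyloxy)-6-methoxy-5-methylphenyl]methyl}-7-hydroxy-2,2,6-trimethylchroman-4-one | CC1(C)CC(=O)c2c(OCc3ccccc3)c(C)c(O)c(Cc3c(OCc4ccccc4)cc(OCc4ccccc4)c(C)c3OC)c2O1
F10 | step 14 | 8-[(2,4-dihydroxy-6-methoxy-5-methylphenyl)methyl]-5,7-dihydroxy-2,2,6-trimethylchroman-4-one | CC1(C)CC(=O)c2c(O)c(C)c(O)c(Cc3c(O)cc(O)c(C)c3OC)c2O1
F11 | step 14 | (2R)-2-methylbutanoyl chloride | CC[C@@H](C)C(Cl)=O
A1 | alternative 1 | 5,7-bis(benzyloxy)-8-({2-ethoxy-4-hydroxy-6-methoxy-5-methyl-3-[(2R)-2-methylbutanoyl]phenyl}methyl)-2,2,6-trimethylchroman-4-one | CC[C@@H](C)C(=O)c1c(O)c(C)c(OC)c(Cc2c(OCc3ccccc3)c(C)c(OCc3ccccc3)c3c2OC(C)(C)CC3=O)c1OCC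
A2 | alternative 1 | 3-{[5,7-bis(benzyloxy)-2,2,6-trimethyl-4-oxochroman-8-yl]methyl}-4-methoxy-5-methyl-2H-pyran-2,6(3H)-dione (racemic) | COC1=C(C)C(=O)OC(=O)C1Cc1c(OCc2ccccc2)c(C)c(OCc2ccccc2)c2c1OC(C)(C)CC2=O
A3 | alternative 1 | (4R)-1-ethoxy-4-methylhex-1-yn-3-one | CC[C@@H](C)C(=O)C#COCC
A4 | alternative 2 | (2R)-1-[2,6-bis(benzyloxy)-3-{[5,7-bis(benzyloxy)-2,2,6-trimethyl-2H-chromen-8-yl]methyl}-4-methoxy-5-methylphenyl]-2-methylbutan-1-one | CC[C@@H](C)C(=O)c1c(OCc2ccccc2)c(C)c(OC)c(Cc2c(OCc3ccccc3)c(C)c(OCc3ccccc3)c3C=CC(C)(C)Oc23)c1OCc1ccccc1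
A5 | alternative 2 | (2R)-1-[2,6-bis(benzyloxy)-3-({4,6-bis(benzyloxy)-5-methyl-2-[(2-methylbut-3-yn-2-yl)oxy]phenyl}methyl)-4-methoxy-5-methylphenyl]-2-methylbutan-1-one | CC[C@@H](C)C(=O)c1c(OCc2ccccc2)c(C)c(OC)c(Cc2c(OCc3ccccc3)c(C)c(OCc3ccccc3)cc2OC(C)(C)C#C)c1OCc1ccccc1
A6 | alternative 3 | 5,7-bis(benzyloxy)-8-({2,4-dihydroxy-6-methoxy-5-methyl-3-[(2R)-2-methylbutanoyl]phenyl}methyl)-2,2,6-trimethylchroman-4-one | CC[C@@H](C)C(=O)c1c(O)c(C)c(OC)c(Cc2c(OCc3ccccc3)c(C)c(OCc3ccccc3)c3c2OC(C)(C)CC3=O)c1O
A7 | alternative 3 | 3-{[5,7-bis(benzyloxy)-2,2,6-trimethyl-4-oxochroman-8-yl]methyl}-4-methoxy-5-methyl-6-[(3R)-3-methyl-2-oxopentyl]-2H-pyran-2-one | CC[C@@H](C)C(=O)Cc1oc(=O)c(Cc2c(OCc3ccccc3)c(C)c(OCc3ccccc3)c3c2OC(C)(C)CC3=O)c(OC)c1C
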